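Atom numbers of the target are used for all intermediates: C1–C6 for the carbocycle of the cage (C1 bears CH3, C2 bears Br, C4 bears the cyclohexyl group) and C1'–C6' for the dimethylcyclohexane.

## Analysis of the target

Compound 23 consists of two ring systems joined by one bond. One is a 7-oxabicyclo[2.2.1]heptane cage (carbocycle C1–C6, oxygen bridging C1 and C4), the other a 3,3-dimethylcyclohexane (C1'–C6') attached through C4–C1'. Both bridgeheads are fully substituted, and each ring system carries one secondary bromide next to a quaternary carbon (C2 beside C1, C4' beside C3'). Of the five stereocentres, C1 (R) and C4 (S) are locked to each other by the bridge and C2 (R) holds bromine endo, anti to the oxygen. C1' (S) and C4' (S) are trans, so cage and bromine are both equatorial. The two halves communicate only through the rotating C4–C1' bond, and C2' and C6' are both methylene groups, so the relation of the cage to C1' must come from a reagent or catalyst. The bromides are neopentyl-type, and the C4' bromide is equatorial with no antiperiplanar hydrogen, so they resist substitution and elimination once present but are hard to install by displacement. An equatorial and an axial bromine beside a gem-dimethyl group differ little in energy, so the trans relation in the cyclohexane has to be set kinetically and cannot be left to equilibration at C1'. The strategy rests on the 1,3-relationship in the cage. C2 (C–Br) and C4 (C–O) are separated by the C3 methylene, which is the pattern left when a cyclopropane C2–C3–C4 is opened by an electrophile at one carbon and a nucleophile at the other. Here the nucleophile is the oxygen already bound to C1.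

## Retrosynthetic reasoning

**23 ⇒ 21 + 22 (C2–Br, C4–O).** Cutting these two bonds and joining C2 to C4 turns the cage into the bicyclo[3.1.0]hexanol 21 and the bromenium donor 22. No other pair of bonds removes both hard features of the cage at once, namely the endo neopentyl bromide and the ether between two quaternary carbons. Nothing has to be adjusted afterwards, because 21 and 23 differ only by H against Br. In the forward direction four things must happen:
- bromine must go to C2 and not to the more open C3;
- the ring-fusion bond must break;
- C2 must invert;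
- the C1 oxygen must catch the C4 cation before it loses a proton.

The oxygen lies on the same side of C4 as the departing C2, so closure cannot be concerted with opening. The outcome therefore depends on the configuration of C1 and its anti relation to C3, not on that of C4 in 21.

**21 ⇒ 20 ⇒ 19 ⇒ 18 (C1 carbinol).** A methyl nucleophile would add to ketone 18 from the face away from C3 and leave the hydroxyl syn to C3, the wrong epimer for an endo bromide. The methyl group is therefore cut at a C–H bond (hydride opening of spiro-epoxide 20). The C1–O bond is traced to epoxidation of alkene 19, and the extra carbon to methylenation of 18. The reagent still arrives opposite C3, but now it brings oxygen.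

**18 ⇒ 17 (C2–C3, C2–C4).** Both cyclopropane bonds to C2 are cut, giving diazoketone 17. Its carbene carbon is tied through C1, C6 and C5 to the alkene C4=C3. The tether allows only the cis-fused bicycle, so C2 and C4 form one stereochemical unit. This is the step that relates the future cage to C1', and the alkene face must be chosen by a chiral catalyst. Because 17 is a single enantiomer, an imperfect choice gives a separable diastereomer and does not erode enantiopurity.

**17 ⇒ 15 ⇒ 14 ⇒ 13 (C1–C2, C4=C3).** The diazo carbon is removed from acid 15 (activated as 16), the acid comes from ester 14, and the methylene C3 from ketone 13. After the methylenation C1' is no longer alpha to a carbonyl group and is configurationally safe.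

**13 ⇒ 9 + 10 (C4–C5).** The cut between the ketone carbon and C5 gives the acyl donor 11, made from acid 9, and the three-carbon homoenolate 12, made from 10. Polarity-reversed versions of this bond formation need warm amine base, under which C1' could epimerise. The coupling of 11 with 12 is neutral.

**9 ⇒ 8 ⇒ 7 ⇒ 6 (C4'–Br).** Displacement at C4' would be a neopentyl substitution with an antiperiplanar hydrogen inviting elimination. The C–Br bond is therefore made while C4' is trigonal (ketone 6 to alkenyl bromide 7), and the stereocentre is created by adding hydrogen, not bromine (7 to 8). The C1' substituent is held equatorial by the syn-axial C3' methyl and so controls the face.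

**6 ⇒ 5 ⇒ 4 (second methyl on C3').** The methyl is cut back to the CH2 of siloxycyclopropane 5, which comes from the tetrasubstituted silyl enol ether 4. This places the carbon regiospecifically and without base.

**4 ⇒ 2 + 3, 2 ⇒ 1 (C1'–C2', C5'–C6').** A cycloaddition of diene 2 with acrylate 3 builds the ring, puts the enol ether exactly between C3' and C4', and sets C1' by catalysis. Diene 2 is the silyl dienol ether of enone 1.

## Alternatives that were turned down

**Alternative 1:**
- *Disconnection and key step.* The bromocyclohexane is unzipped at C2'–C3' and C4'–Br, leading back to the cage-bearing 1,5-diene A1. A chiral bromenium carrier would activate the trisubstituted alkene of A1. The methylene terminus of the 1,1-disubstituted alkene would close the ring through a chair, and proton loss from the C1' cation would leave cyclohexene A2.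
- *For.* It is the biomimetic construction. It creates quaternary C3' and the equatorial neopentyl C4'–Br bond in one operation, which is clearly better than the four steps (3 to 6) that the chosen route spends on the same atoms.
- *Against.* Bromenium ions pass from alkene to alkene faster than most cyclisations proceed, so reagent control over C4' is fragile, and the cage stereocentres are too remote to help. The proton can leave from C2' as well as C6'. C1' emerges trigonal, so the C4/C1' relation would have to be set by hydrogenating a trisubstituted alkene beside quaternary C4, in the presence of two C–Br bonds and with nothing to distinguish the faces. A1 also already contains the finished cage with its endo bromide, so the harder half of the problem is only postponed.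
- *Comparison.* The chosen strategy gives up the direct bromocyclisation. In return it solves the cage and fixes C1' at the outset.

**Alternative 2:**
- *Disconnection and key step.* O–C4 and C1–C2 are cut, giving the cyclopropane 1,1-diester A3 with a tethered methyl ketone. A Lewis acid would open the C4–C2 bond, the ketone oxygen would bond to C4 and the malonate carbon to C1, giving the bridged diester A4.
- *For.* Formal (3+2) additions of acceptor-activated cyclopropanes to carbonyl groups are an established class. They proceed with inversion at the donor carbon, so C4 could be relayed. On precedent this step stands better than step 16.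
- *Against.* C4 bears only alkyl groups and is a weak donor. A ketone is a poor partner and would have to form fully substituted C1 next to quaternary C2. The bridging mode demands an unfavourable fold of the tether. A4 carries two esters where 23 has H and Br. One must be removed and the other exchanged for bromine by a radical decarboxylation, which would take up bromine from the open exo face and give the wrong epimer. That costs at least four further steps. Enantiopure A3 is also no easier to reach than 18.
- *Comparison.* The chosen strategy trades precedent for an endgame that needs no correction.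

**Alternative 3:**
- *Disconnection and key step.* C1–C2 and C3–C4 are cut, giving furan A5 and 2-bromoacrolein A6. A chiral Lewis acid would join them to the oxanorbornene A7 with bromine endo and formyl exo.
- *For.* The route is convergent, the catalytic asymmetric cycloaddition is well established for simple furans, and C1, C2 and C4 are set in one step. In convergence it beats the linear chosen route.
- *Against.* A 2,5-dialkylfuran gives an adduct with two quaternary bridgeheads, which reverts easily. The two furan termini differ only in size, so regiocontrol is weak. After the cycloaddition the formyl group must be excised with retention from a tertiary alpha-bromo carbon, where a decarbonylation metal can insert into C–Br instead. The alkene must then be saturated without hydrogenolysis. A5 also needs the same bromocyclohexyl block as 9.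
- *Comparison.* The chosen strategy installs C2–H and C2–Br directly in their final arrangement.

Key step: step 16

Assumption: the antipode of the chiral catalyst named in step 2 follows the accepted transition-state model; both antipodes are commercial, and the other one is taken if a first run shows the opposite sense of induction. For step 12 both ligand antipodes are also commercial, and a first run settles the choice.

## Route

Step 1
Reactants: 1 3-methylbut-3-en-2-one
Product: 2 3-methyl-2-(triisopropylsilyloxy)buta-1,3-diene
Conditions: TIPSOTf, Et3N, CH2Cl2, 0 °C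
Reagents that add atoms: triisopropylsilyl trifluoromethanesulfonate, CC(C)[Si](C(C)C)(C(C)C)OS(=O)(=O)C(F)(F)F
Why: Soft enolisation with silyl triflate and amine; only the methyl group carries alpha-hydrogens, so a single 2-silyloxydiene can form, and the bulky silyl group lets it survive the strong Lewis acid of step 2.

Step 2
Reactants: 2 3-methyl-2-(triisopropylsilyloxy)buta-1,3-diene, 3 2,2,2-trifluoroethyl acrylate
Product: 4 2,2,2-trifluoroethyl (1S)-3-methyl-4-(triisopropylsilyloxy)cyclohex-3-ene-1-carboxylate
Conditions: (R)-diphenylprolinol-derived o-tolyl-oxazaborolidine, Tf2NH (10 mol % each), CH2Cl2, −78 → −40 °C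
Reagents that add atoms: none
Why: Catalytic enantioselective Diels–Alder reaction of a 2-silyloxydiene with an activated acrylate. The silyloxy group is a stronger donor than methyl and directs the ester para to C4', which places the enol ether between C3' and C4'. The cationic oxazaborolidine shields one face of the bound acrylate and sets C1' (S), the only stereocentre.

Step 3
Reactants: 4 2,2,2-trifluoroethyl (1S)-3-methyl-4-(triisopropylsilyloxy)cyclohex-3-ene-1-carboxylate
Product: 5 2,2,2-trifluoroethyl (3S)-1-methyl-6-(triisopropylsilyloxy)bicyclo[4.1.0]heptane-3-carboxylate (both ring-fusion diastereomers)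
Conditions: Et2Zn, CH2I2, CH2Cl2, 0 °C → rt
Reagents that add atoms: diiodomethane, ICI
Why: Furukawa variant of the Simmons–Smith cyclopropanation; the electron-rich enol ether is the only alkene and reacts with the electrophilic zinc carbenoid. The two new ring-fusion centres need no control because both disappear in step 4.

Step 4
Reactants: 5 2,2,2-trifluoroethyl (3S)-1-methyl-6-(triisopropylsilyloxy)bicyclo[4.1.0]heptane-3-carboxylate
Product: 6 2,2,2-trifluoroethyl (1S)-3,3-dimethyl-4-oxocyclohexane-1-carboxylate
Conditions: CF3CO2H, CH2Cl2, 0 °C → rt; aq. NaHCO3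
Reagents that add atoms: none
Why: Acid opening of a siloxycyclopropane, the classical regiospecific alpha-methylation. The proton goes to the unsubstituted CH2, the exocyclic C4'–CH2 bond breaks under the push of oxygen, and the CH2 becomes the second methyl on C3'. No base is present, so C1' is untouched.

Step 5
Reactants: 6 2,2,2-trifluoroethyl (1S)-3,3-dimethyl-4-oxocyclohexane-1-carboxylate
Product: 7 2,2,2-trifluoroethyl (1S)-4-bromo-5,5-dimethylcyclohex-3-ene-1-carboxylate
Conditions: (PhO)3P, Br2, CH2Cl2, −60 °C; then 6, Et3N, −60 °C → reflux
Reagents that add atoms: bromine, BrBr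
Why: Conversion of an enolisable ketone into an alkenyl bromide with a halophosphonium reagent. C3' is quaternary, so HBr can only be lost towards C5' and one regioisomer results; triethylamine is too weak to enolise the ester.

Step 6
Reactants: 7 2,2,2-trifluoroethyl (1S)-4-bromo-5,5-dimethylcyclohex-3-ene-1-carboxylate
Product: 8 2,2,2-trifluoroethyl (1S,4S)-4-bromo-3,3-dimethylcyclohexane-1-carboxylate
Conditions: Mn(dpm)3 (10 mol %), PhSiH3, t-BuOOH, i-PrOH, rt
Reagents that add atoms: none
Why: Metal-hydride hydrogen-atom-transfer hydrogenation, a radical method that saturates alkenyl halides without hydrogenolysis; H adds to C5' and gives the bromine-stabilised C4' radical. The ester stays equatorial to avoid the syn-axial C3' methyl. The second hydrogen atom should arrive along the axial line on the face away from that methyl, so bromine ends equatorial and trans to the ester (4'S).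

Step 7
Reactants: 8 2,2,2-trifluoroethyl (1S,4S)-4-bromo-3,3-dimethylcyclohexane-1-carboxylate
Product: 9 (1S,4S)-4-bromo-3,3-dimethylcyclohexane-1-carboxylic acid
Conditions: LiOH·H2O, THF/H2O, 0 °C; 1 M HCl
Reagents that add atoms: lithium hydroxide, [Li+].[OH-]
Why: Saponification of an activated ester, fast enough at 0 °C that C1' should not epimerise; the equatorial neopentyl bromide has no antiperiplanar hydrogen and no open rear side.

Step 8
Reactants: 9 (1S,4S)-4-bromo-3,3-dimethylcyclohexane-1-carboxylic acid, 10 methyl 3-iodopropanoate
Product: 13 methyl 4-[(1S,4S)-4-bromo-3,3-dimethylcyclohexyl]-4-oxobutanoate, via acid chloride 11 (not isolated), via zinc homoenolate 12 (not isolated)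
Conditions: 9, (COCl)2, cat. DMF, CH2Cl2, 0 °C → rt, evaporate; separately 10, Zn dust (TMSCl-activated), THF, 35 °C; combine, Pd(PPh3)4 (5 mol %), THF, 0 °C → rt
Reagents that add atoms: none
Why: Negishi-type acylation of a zinc homoenolate by an acid chloride, which forms C4–C5 under neutral conditions so that C1', alpha to the new ketone, is not enolised. Palladium inserts into the acyl chloride far faster than into the hindered secondary bromide.

Step 9
Reactants: 13 methyl 4-[(1S,4S)-4-bromo-3,3-dimethylcyclohexyl]-4-oxobutanoate
Product: 14 methyl 4-[(1S,4S)-4-bromo-3,3-dimethylcyclohexyl]pent-4-enoate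
Conditions: Zn, CH2Br2, TiCl4, THF (reagent aged at 5 °C); then 13, CH2Cl2, 0 °C → rt
Reagents that add atoms: dibromomethane, BrCBr
Why: Lombardo methylenation; the gem-dimetallic reagent is non-basic, prefers ketones to esters and is the standard choice for ketones with an epimerisable alpha-centre.

Step 10
Reactants: 14 methyl 4-[(1S,4S)-4-bromo-3,3-dimethylcyclohexyl]pent-4-enoate
Product: 15 4-[(1S,4S)-4-bromo-3,3-dimethylcyclohexyl]pent-4-enoic acid
Conditions: LiOH, THF/MeOH/H2O, rt; 1 M HCl to pH 3
Reagents that add atoms: lithium hydroxide, [Li+].[OH-]
Why: Plain saponification; C1' is now allylic and not alpha to a carbonyl group, so no stereocentre is at risk.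

Step 11
Reactants: 15 4-[(1S,4S)-4-bromo-3,3-dimethylcyclohexyl]pent-4-enoic acid
Product: 17 5-[(1S,4S)-4-bromo-3,3-dimethylcyclohexyl]-1-diazohex-5-en-2-one, via mixed anhydride 16 (not isolated)
Conditions: i-BuOCOCl, N-methylmorpholine, THF, −20 °C; then CH2N2, Et2O, 0 °C → rt
Reagents that add atoms: diazomethane, C=[N+]=[N-]
Why: Acylation of diazomethane by a mixed carbonic anhydride, the first stage of the Arndt–Eistert sequence. This activation releases no HCl that could add to the 1,1-disubstituted alkene.

Step 12
Reactants: 17 5-[(1S,4S)-4-bromo-3,3-dimethylcyclohexyl]-1-diazohex-5-en-2-one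
Product: 18 (1R,5S)-5-[(1S,4S)-4-bromo-3,3-dimethylcyclohexyl]bicyclo[3.1.0]hexan-2-one
Conditions: [Cu(MeCN)4]PF6 (5 mol %), t-Bu-bis(oxazoline) (6 mol %, antipode chosen to give 18), CH2Cl2, slow addition of 17, rt
Reagents that add atoms: none
Why: Catalytic asymmetric intramolecular cyclopropanation of an unsaturated diazoketone through a copper carbene. The three-atom tether enforces the cis fusion, so C2 and C4 are set together. The ligand selects the Re face of alkene carbon C4, for which the substrate has no bias; the minor product is a diastereomer and is removed by chromatography.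

Step 13
Reactants: 18 (1R,5S)-5-[(1S,4S)-4-bromo-3,3-dimethylcyclohexyl]bicyclo[3.1.0]hexan-2-one
Product: 19 (1S,5S)-1-[(1S,4S)-4-bromo-3,3-dimethylcyclohexyl]-4-methylidenebicyclo[3.1.0]hexane
Conditions: MePPh3Br, KOt-Bu, THF, 0 °C → rt
Reagents that add atoms: methyltriphenylphosphonium bromide, C[P+](c1ccccc1)(c1ccccc1)c1ccccc1.[Br-]
Why: Wittig methylenation of a cyclopropyl ketone; the alpha-CH is a ring-fusion carbon that can only be cis, so nothing can epimerise.

Step 14
Reactants: 19 (1S,5S)-1-[(1S,4S)-4-bromo-3,3-dimethylcyclohexyl]-4-methylidenebicyclo[3.1.0]hexane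
Product: 20 (1R,2R,5S)-5-[(1S,4S)-4-bromo-3,3-dimethylcyclohexyl]spiro[bicyclo[3.1.0]hexane-2,2'-oxirane], oxygen anti to the cyclopropane methylene
Conditions: dimethyldioxirane, acetone, −20 → 0 °C
Reagents that add atoms: dimethyldioxirane, CC1(C)OO1
Why: Epoxidation of a 1,1-disubstituted alkene. The endo hydrogen of C3 and the boat-like fold of the bicycle shield one face, so oxygen should arrive anti to C3 and set C1 (R). The neutral reagent spares the acid-labile cyclopropyl-substituted epoxide.

Step 15
Reactants: 20 (1R,2R,5S)-5-[(1S,4S)-4-bromo-3,3-dimethylcyclohexyl]spiro[bicyclo[3.1.0]hexane-2,2'-oxirane]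
Product: 21 (1R,2R,5S)-5-[(1S,4S)-4-bromo-3,3-dimethylcyclohexyl]-2-methylbicyclo[3.1.0]hexan-2-ol, hydroxyl anti and methyl syn to the cyclopropane methylene
Conditions: LiAlH4, Et2O, 0 °C; Na2SO4·10H2O
Reagents that add atoms: none
Why: SN2 opening of the epoxide by hydride at its unsubstituted carbon, which turns that carbon into the C1 methyl and leaves the C1–O bond intact. The neopentyl-type cyclohexyl bromide is displaced by hydride far more slowly than a terminal epoxide carbon.

Step 16
Reactants: 21 (1R,2R,5S)-5-[(1S,4S)-4-bromo-3,3-dimethylcyclohexyl]-2-methylbicyclo[3.1.0]hexan-2-ol, 22 N-bromosuccinimide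
Product: 23 (1R,2R,4S)-2-bromo-4-[(1S,4S)-4-bromo-3,3-dimethylcyclohexyl]-1-methyl-7-oxabicyclo[2.2.1]heptane (C2 bromine endo)
Conditions: 22 (1.1 equiv), Ph3P=S (10 mol %), NaHCO3 (s), 4 Å MS, CH2Cl2, −40 → 0 °C, dark
Reagents that add atoms: none
Why: Proposed new method: the sulfide-activated bromenium ion from 22, held near C2 by a hydrogen bond from the C1 hydroxyl, attacks the secondary cyclopropane carbon C2 at its corner (SE2 with inversion) while the strained ring-fusion bond C2–C4 breaks, so the three- and five-membered rings merge into the six-membered carbocycle and the positive charge settles on tertiary C4. The oxygen cannot reach the rear of the breaking bond, so ether formation is a second event: the cation folds into a boat, the hydroxyl adds across the ring and the succinimide anion takes the proton, which keeps the medium neutral. Ring by ring, the carbocycle C1–C6 arises by ring expansion and not by a closure, and the single new O–C4 bond closes both oxolane rings (O–C1–C2–C3–C4 and O–C1–C6–C5–C4) by transannular, formally 5-exo capture of the cation. The closest known reaction types are the Lewis-base-catalysed 1,3-bromocyclisation of cyclopropanes carrying a tethered oxygen or nitrogen nucleophile, the bromination of simple cyclopropanes with inversion at the carbon that takes bromine, and the acid-induced opening of 2-methylbicyclo[3.1.0]hexan-2-ols across the same fusion bond; none of them joins bromine attack at a ring-fusion carbon of an unactivated trialkylcyclopropane to a transannular ether closure. C2 is controlled by the inversion: with the hydroxyl anti to C3 the incoming bromine ends trans to the C1 oxygen on the new six-membered ring, that is endo (2R). C4 passes through a planar cation and is rewritten by the tether, because only the lobe on the side of the C1 oxygen can be bridged, so C4 (S) follows from C1 (R), which is untouched. The step needs cleavage of the fusion bond instead of the peripheral C3–C4 bond, which leads to the same cation after attack at the more open C3; in favour of the fusion bond speak the larger strain relief, the hydroxyl-guided delivery, and the fact that after peripheral cleavage the oxygen could only close a four-membered ether. It also needs the tertiary cyclopropylcarbinol to survive, which the buffered, acid-free and dark conditions are meant to secure.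

## Compound list

1 | 3-methylbut-3-en-2-one | CC(=O)C(C)=C | starting material
2 | 3-methyl-2-(triisopropylsilyloxy)buta-1,3-diene | C=C(C)C(=C)O[Si](C(C)C)(C(C)C)C(C)C | intermediate
3 | 2,2,2-trifluoroethyl acrylate | C=CC(=O)OCC(F)(F)F | starting material
4 | 2,2,2-trifluoroethyl (1S)-3-methyl-4-(triisopropylsilyloxy)cyclohex-3-ene-1-carboxylate | CC1=C(O[Si](C(C)C)(C(C)C)C(C)C)CC[C@H](C(=O)OCC(F)(F)F)C1 | intermediate
5 | 2,2,2-trifluoroethyl (3S)-1-methyl-6-(triisopropylsilyloxy)bicyclo[4.1.0]heptane-3-carboxylate, both ring-fusion diastereomers | CC12C[C@@H](C(=O)OCC(F)(F)F)CCC1(O[Si](C(C)C)(C(C)C)C(C)C)C2 | intermediate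
6 | 2,2,2-trifluoroethyl (1S)-3,3-dimethyl-4-oxocyclohexane-1-carboxylate | CC1(C)C[C@@H](C(=O)OCC(F)(F)F)CCC1=O | intermediate
7 | 2,2,2-trifluoroethyl (1S)-4-bromo-5,5-dimethylcyclohex-3-ene-1-carboxylate | CC1(C)C[C@@H](C(=O)OCC(F)(F)F)CC=C1Br | intermediate
8 | 2,2,2-trifluoroethyl (1S,4S)-4-bromo-3,3-dimethylcyclohexane-1-carboxylate | CC1(C)C[C@@H](C(=O)OCC(F)(F)F)CC[C@@H]1Br | intermediate
9 | (1S,4S)-4-bromo-3,3-dimethylcyclohexane-1-carboxylic acid | CC1(C)C[C@@H](C(=O)O)CC[C@@H]1Br | intermediate
10 | methyl 3-iodopropanoate | COC(=O)CCI | starting material
11 | (1S,4S)-4-bromo-3,3-dimethylcyclohexane-1-carbonyl chloride | CC1(C)C[C@@H](C(=O)Cl)CC[C@@H]1Br | intermediate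
12 | (3-methoxy-3-oxopropyl)zinc iodide | COC(=O)CC[Zn]I | intermediate
13 | methyl 4-[(1S,4S)-4-bromo-3,3-dimethylcyclohexyl]-4-oxobutanoate | CC1(C)C[C@@H](C(=O)CCC(=O)OC)CC[C@@H]1Br | intermediate
14 | methyl 4-[(1S,4S)-4-bromo-3,3-dimethylcyclohexyl]pent-4-enoate | CC1(C)C[C@@H](C(=C)CCC(=O)OC)CC[C@@H]1Br | intermediate
15 | 4-[(1S,4S)-4-bromo-3,3-dimethylcyclohexyl]pent-4-enoic acid | CC1(C)C[C@@H](C(=C)CCC(=O)O)CC[C@@H]1Br | intermediate
16 | 4-[(1S,4S)-4-bromo-3,3-dimethylcyclohexyl]pent-4-enoic isobutyl carbonic anhydride | CC1(C)C[C@@H](C(=C)CCC(=O)OC(=O)OCC(C)C)CC[C@@H]1Br | intermediate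
17 | 5-[(1S,4S)-4-bromo-3,3-dimethylcyclohexyl]-1-diazohex-5-en-2-one | CC1(C)C[C@@H](C(=C)CCC(=O)C=[N+]=[N-])CC[C@@H]1Br | intermediate
18 | (1R,5S)-5-[(1S,4S)-4-bromo-3,3-dimethylcyclohexyl]bicyclo[3.1.0]hexan-2-one | CC1(C)C[C@@H]([C@@]23CCC(=O)[C@@H]2C3)CC[C@@H]1Br | intermediate
19 | (1S,5S)-1-[(1S,4S)-4-bromo-3,3-dimethylcyclohexyl]-4-methylidenebicyclo[3.1.0]hexane | CC1(C)C[C@@H]([C@@]23CCC(=C)[C@@H]2C3)CC[C@@H]1Br | intermediate
20 | (1R,2R,5S)-5-[(1S,4S)-4-bromo-3,3-dimethylcyclohexyl]spiro[bicyclo[3.1.0]hexane-2,2'-oxirane] | CC1(C)C[C@@H]([C@@]23CC[C@@]4(OC4)[C@@H]2C3)CC[C@@H]1Br | intermediate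
21 | (1R,2R,5S)-5-[(1S,4S)-4-bromo-3,3-dimethylcyclohexyl]-2-methylbicyclo[3.1.0]hexan-2-ol | CC1(C)C[C@@H]([C@@]23CC[C@@](C)(O)[C@@H]2C3)CC[C@@H]1Br | intermediate
22 | N-bromosuccinimide | O=C1CCC(=O)N1Br | starting material
23 | (1R,2R,4S)-2-bromo-4-[(1S,4S)-4-bromo-3,3-dimethylcyclohexyl]-1-methyl-7-oxabicyclo[2.2.1]heptane | CC1(C)C[C@@H]([C@@]23CC[C@@](C)(O2)[C@H](Br)C3)CC[C@@H]1Br | target

## Step count and least certain steps

Total step count: 16. Longest linear sequence: 16 steps (1 → 23); 3, 10 and 22 are bought and enter directly.

**Step 16 (key step).** The most likely failure is bromenium attack at the open methylene corner C3 with cleavage of the peripheral C3–C4 bond, which is sterically easier and reaches the same tertiary cation. Three further risks follow: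
- ionisation of the tertiary cyclopropylcarbinol by traces of acid;
- proton loss, or hydride shift from C1', at the C4 cation before the ring has folded into the boat;
- rear-side capture of C4 by an external nucleophile.

The fallback keeps a cyclopropane but opens it by known chemistry. It sets out from 17 and comes back at 23. Cyclopropanation of 17 with the ligand antipodal to that chosen for 18 should give the diastereomeric ketone (1S,5R)-5-[(1S,4S)-4-bromo-3,3-dimethylcyclohexyl]bicyclo[3.1.0]hexan-2-one F1. Methylmagnesium bromide with CeCl3 converts it into the tertiary alcohol (1S,2R,5R)-5-[(1S,4S)-4-bromo-3,3-dimethylcyclohexyl]-2-methylbicyclo[3.1.0]hexan-2-ol F2, whose C1 configuration does not matter. Dilute aqueous acid ionises C1, and the fusion bond opens in the cyclopropylcarbinyl-to-homoallyl manner. Water enters at C4 from the rear, with inversion, which is why the opposite cyclopropane is required. The product is (1S)-1-[(1S,4S)-4-bromo-3,3-dimethylcyclohexyl]-4-methylcyclohex-3-en-1-ol F3, which has the C4 configuration of 23. Treatment of F3 with 22 closes the cage by transannular bromoetherification. Only the bromonium ion on the face opposite the hydroxyl can be captured, oxygen bonds to the tertiary C1, and bromine is left endo at C2.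

**Step 12.** Facial selection by the copper carbene may be poor, because diazoketone-derived carbenes are less tightly organised than those of diazoesters. Carbene dimerisation competes if the addition is too fast. The fallback relays the configuration from a carbinol centre. It sets out from 17 and returns at 18. One equivalent of HCl in ether turns 17 into 1-chloro-5-[(1S,4S)-4-bromo-3,3-dimethylcyclohexyl]hex-5-en-2-one F4. Corey–Bakshi–Shibata reduction gives (2R)-1-chloro-5-[(1S,4S)-4-bromo-3,3-dimethylcyclohexyl]hex-5-en-2-ol F5, and base closes it to (2R)-2-{3-[(1S,4S)-4-bromo-3,3-dimethylcyclohexyl]but-3-en-1-yl}oxirane F6. Lithium tetramethylpiperidide lithiates the terminal epoxide carbon, and the carbenoid adds to the tethered alkene. This should give (1R,2R,5S)-5-[(1S,4S)-4-bromo-3,3-dimethylcyclohexyl]bicyclo[3.1.0]hexan-2-ol F7, with the hydroxyl trans to the cyclopropane as is the rule for this closure. Dess–Martin oxidation leads to 18.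

**Step 6.** Hydrogen-atom delivery from the equatorial side would give the cis isomer, and sluggish transfer to the hindered bromoalkene could allow loss of bromine. The fallback makes the C–Br bond by substitution. It sets out from 6 and returns at 8. L-Selectride at −78 °C attacks the ketone equatorially, with a cold quench so that the alkoxide does not attack the activated ester. This gives the axial alcohol 2,2,2-trifluoroethyl (1S,4R)-4-hydroxy-3,3-dimethylcyclohexane-1-carboxylate F8. An Appel reaction with CBr4 and tri-n-octylphosphine in warm toluene, with an alkene as acid scavenger, then replaces oxygen by bromine with inversion. Elimination towards C5' is the price of this variant.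

**Step 5.** Bromide addition to a carbonyl carbon beside a quaternary centre may be slow, and alpha-bromination may compete. The fallback sets out from 6 and returns at 7. LiHMDS and N-phenyltriflimide at −78 °C give 2,2,2-trifluoroethyl (1S)-5,5-dimethyl-4-(trifluoromethylsulfonyloxy)cyclohex-3-ene-1-carboxylate F9. Ruthenium-catalysed triflate–halide exchange with LiBr then converts it into the alkenyl bromide.

**Step 14.** Some attack on the face syn to C3 is possible, and the cyclopropyl-substituted epoxide may rearrange under acid during isolation. The fallback uses a bulkier oxidant and no isolated epoxide. It sets out from 19 and returns at 21. OsO4/NMO should give (1R,2R,5S)-5-[(1S,4S)-4-bromo-3,3-dimethylcyclohexyl]-2-(hydroxymethyl)bicyclo[3.1.0]hexan-2-ol F10. Selective tosylation of the primary hydroxyl gives [(1R,2R,5S)-5-[(1S,4S)-4-bromo-3,3-dimethylcyclohexyl]-2-hydroxybicyclo[3.1.0]hexan-2-yl]methyl 4-methylbenzenesulfonate F11, and LiAlH4 reduces the CH2–O carbon to the methyl group.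

## Further compounds

F1 | step 16 | (1S,5R)-5-[(1S,4S)-4-bromo-3,3-dimethylcyclohexyl]bicyclo[3.1.0]hexan-2-one | CC1(C)C[C@@H]([C@]23CCC(=O)[C@H]2C3)CC[C@@H]1Br
F2 | step 16 | (1S,2R,5R)-5-[(1S,4S)-4-bromo-3,3-dimethylcyclohexyl]-2-methylbicyclo[3.1.0]hexan-2-ol | CC1(C)C[C@@H]([C@]23CC[C@@](C)(O)[C@H]2C3)CC[C@@H]1Br
F3 | step 16 | (1S)-1-[(1S,4S)-4-bromo-3,3-dimethylcyclohexyl]-4-methylcyclohex-3-en-1-ol | CC1(C)C[C@@H]([C@@]2(O)CC=C(C)CC2)CC[C@@H]1Br
F4 | step 12 | 1-chloro-5-[(1S,4S)-4-bromo-3,3-dimethylcyclohexyl]hex-5-en-2-one | CC1(C)C[C@@H](C(=C)CCC(=O)CCl)CC[C@@H]1Br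
F5 | step 12 | (2R)-1-chloro-5-[(1S,4S)-4-bromo-3,3-dimethylcyclohexyl]hex-5-en-2-ol | CC1(C)C[C@@H](C(=C)CC[C@@H](O)CCl)CC[C@@H]1Br
F6 | step 12 | (2R)-2-{3-[(1S,4S)-4-bromo-3,3-dimethylcyclohexyl]but-3-en-1-yl}oxirane | CC1(C)C[C@@H](C(=C)CC[C@@H]2CO2)CC[C@@H]1Br
F7 | step 12 | (1R,2R,5S)-5-[(1S,4S)-4-bromo-3,3-dimethylcyclohexyl]bicyclo[3.1.0]hexan-2-ol | CC1(C)C[C@@H]([C@@]23CC[C@@H](O)[C@@H]2C3)CC[C@@H]1Br
F8 | step 6 | 2,2,2-trifluoroethyl (1S,4R)-4-hydroxy-3,3-dimethylcyclohexane-1-carboxylate | CC1(C)C[C@@H](C(=O)OCC(F)(F)F)CC[C@H]1O
F9 | step 5 | 2,2,2-trifluoroethyl (1S)-5,5-dimethyl-4-(trifluoromethylsulfonyloxy)cyclohex-3-ene-1-carboxylate | CC1(C)C[C@@H](C(=O)OCC(F)(F)F)CC=C1OS(=O)(=O)C(F)(F)F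
F10 | step 14 | (1R,2R,5S)-5-[(1S,4S)-4-bromo-3,3-dimethylcyclohexyl]-2-(hydroxymethyl)bicyclo[3.1.0]hexan-2-ol | CC1(C)C[C@@H]([C@@]23CC[C@@](CO)(O)[C@@H]2C3)CC[C@@H]1Br
F11 | step 14 | [(1R,2R,5S)-5-[(1S,4S)-4-bromo-3,3-dimethylcyclohexyl]-2-hydroxybicyclo[3.1.0]hexan-2-yl]methyl 4-methylbenzenesulfonate | CC1(C)C[C@@H]([C@@]23CC[C@@](COS(=O)(=O)c4ccc(C)cc4)(O)[C@@H]2C3)CC[C@@H]1Br
A1 | alternative 1 | (1R,2R,4S)-2-bromo-1-methyl-4-(6-methylhepta-1,5-dien-2-yl)-7-oxabicyclo[2.2.1]heptane | CC(C)=CCCC(=C)[C@@]12CC[C@@](C)(O1)[C@H](Br)C2
A2 | alternative 1 | (1R,2R,4S)-2-bromo-4-[(4S)-4-bromo-5,5-dimethylcyclohex-1-en-1-yl]-1-methyl-7-oxabicyclo[2.2.1]heptane | CC1(C)CC(=CC[C@@H]1Br)[C@@]23CC[C@@](C)(O2)[C@H](Br)C3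
A3 | alternative 2 | dimethyl (2R)-2-[(1S,4S)-4-bromo-3,3-dimethylcyclohexyl]-2-(3-oxobutyl)cyclopropane-1,1-dicarboxylate | CC1(C)C[C@@H]([C@@]2(CCC(C)=O)CC2(C(=O)OC)C(=O)OC)CC[C@@H]1Br
A4 | alternative 2 | dimethyl (1R,4S)-4-[(1S,4S)-4-bromo-3,3-dimethylcyclohexyl]-1-methyl-7-oxabicyclo[2.2.1]heptane-2,2-dicarboxylate | CC1(C)C[C@@H]([C@@]23CC[C@@](C)(O2)C(C(=O)OC)(C(=O)OC)C3)CC[C@@H]1Br
A5 | alternative 3 | 2-[(1S,4S)-4-bromo-3,3-dimethylcyclohexyl]-5-methylfuran | CC1(C)C[C@@H](c2ccc(C)o2)CC[C@@H]1Br
A6 | alternative 3 | 2-bromoprop-2-enal (2-bromoacrolein) | C=C(Br)C=O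
A7 | alternative 3 | (1R,2R,4S)-2-bromo-4-[(1S,4S)-4-bromo-3,3-dimethylcyclohexyl]-1-methyl-7-oxabicyclo[2.2.1]hept-5-ene-2-carbaldehyde (bromine endo, formyl exo) | CC1(C)C[C@@H]([C@@]23C=C[C@@](C)(O2)[C@](C=O)(Br)C3)CC[C@@H]1Br
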